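## Retrosynthetic overview

1. The 8a-hydroxy-Δ9(9a) unsaturated lactone is opened last from an 8a,9-α-epoxide of a β,γ-unsaturated lactone by base (E1cB).
2. Ring B and the lactone come from one ester-tethered, exo intramolecular Diels–Alder reaction of a 3-(cyclohexenyl)acrylate of a tertiary cyclopent-2-enol; ring A is carried in the diene.
3. The cyclopentenol (ring C) comes from MeLi/CeCl3 addition to a 5-substituted cyclopent-2-enone, itself closed by ring-closing metathesis of a vinyl ketone.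
4. The piperidine comes from cis-selective reduction of a cyclic imine formed from a δ-amino ketone; it is N-acetylated early.
5. Key C–C bond C11–C2′: intermolecular Mannich addition of the titanium enolate of methyl pent-4-enoate to an (S)-tert-butanesulfinyl aldimine. Ring order: piperidine, then ring C, then ring B together with the lactone.

Locants (one-line convention): the core is numbered as 3,4-ethanonaphtho[2,3-c]furan-1(3H)-one: C1 lactone C=O, O2, C3 (CMe), C3a, C4, C4a–C8a, C9, C9a, bridge C10 (on C4) and C11 (on C3, carrying piperidine C2′); α is the face of H-3a; the target is (3R,3aS,4S,4aS,8aS,11R,2′S,6′S).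

## Route

Step 1
Reactants: 1 ethyl 5-oxohexanoate
Product: 2 ethyl 4-(2-methyl-1,3-dioxolan-2-yl)butanoate
Conditions: HOCH2CH2OH (3 equiv), TsOH·H2O (5 mol %), toluene, reflux, Dean–Stark
Reagents that add atoms: ethylene glycol OCCO
Why: Acid-catalysed ketalisation with azeotropic water removal masks the ketone against the later hydride and enolate steps and leaves the ester untouched; no stereocentre is formed.

Step 2
Reactants: 2 ethyl 4-(2-methyl-1,3-dioxolan-2-yl)butanoate
Product: 3 4-(2-methyl-1,3-dioxolan-2-yl)butanal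
Conditions: (Me2CHCH2)2AlH (1.1 equiv), CH2Cl2, −78 °C; MeOH, then aq. potassium sodium tartrate
Reagents that add atoms: none
Why: Partial hydride reduction of the ester stops at the aldehyde because the tetrahedral aluminium hemiacetal is stable at −78 °C; the ketal is inert.

Step 3
Reactants: 3 4-(2-methyl-1,3-dioxolan-2-yl)butanal; 4 (S)-2-methylpropane-2-sulfinamide
Product: 5 (S,E)-2-methyl-N-[4-(2-methyl-1,3-dioxolan-2-yl)butylidene]propane-2-sulfinamide
Conditions: pyrrolidine (10 mol %), 4 Å molecular sieves, CH2Cl2, 23 °C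
Reagents that add atoms: none
Why: Amine-catalysed condensation of the aldehyde with the sulfinamide gives the E-configured N-sulfinyl aldimine under non-acidic conditions that keep the ketal and the sulfur stereocentre.

Step 4
Reactants: 6 methyl pent-4-enoate; 5 (S,E)-2-methyl-N-[4-(2-methyl-1,3-dioxolan-2-yl)butylidene]propane-2-sulfinamide
Product: 9 methyl (2R,3S)-3-{[(S)-tert-butylsulfinyl]amino}-6-(2-methyl-1,3-dioxolan-2-yl)-2-(prop-2-en-1-yl)hexanoate, via lithium enolate 7 (not isolated), via titanium enolate 8 (not isolated)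
Conditions: LiN(CHMe2)2, THF, −78 °C; ClTi(OCHMe2)3 (2 equiv), −78 °C; then 5, −78 °C; aq. NH4Cl
Reagents that add atoms: none
Why: In this fragment-joining Mannich addition the titanium (E)-enolate reacts through a chair Zimmerman–Traxler transition state with titanium bound to the sulfinyl imine, so the (S)-sulfinyl group directs attack to the imine face that gives 3S (C2′) and the E-enolate/E-imine pairing gives the syn 2R centre (C11).

Step 5
Reactants: 9 methyl (2R,3S)-3-{[(S)-tert-butylsulfinyl]amino}-6-(2-methyl-1,3-dioxolan-2-yl)-2-(prop-2-en-1-yl)hexanoate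
Product: 12 methyl (2R)-2-[(2S,6S)-6-methylpiperidin-2-yl]pent-4-enoate, via amino ketone 10 (not isolated), via cyclic imine 11 (not isolated)
Conditions: HCl (4 M in dioxane), MeOH, 0 to 23 °C; 1 M aq. HCl, 23 °C; Et3N to pH 7; NaBH4, MeOH, −20 °C
Reagents that add atoms: none
Why: Acid removes the sulfinyl group and the ketal, the δ-amino ketone condenses to the six-membered imine, and axial hydride attack on its half-chair (C2′ substituent equatorial) gives the cis-2,6-disubstituted piperidine (6′S) in this imine reduction.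

Step 6
Reactants: 12 methyl (2R)-2-[(2S,6S)-6-methylpiperidin-2-yl]pent-4-enoate
Product: 13 methyl (2R)-2-[(2S,6S)-1-acetyl-6-methylpiperidin-2-yl]pent-4-enoate
Conditions: AcCl, Et3N, DMAP (cat.), CH2Cl2, 0 to 40 °C
Reagents that add atoms: acetyl chloride CC(Cl)=O
Why: DMAP-catalysed N-acylation installs the acetamide of the target early, where it also protects the hindered nitrogen through the organometallic, thermal and oxidative steps that follow.

Step 7
Reactants: 13 methyl (2R)-2-[(2S,6S)-1-acetyl-6-methylpiperidin-2-yl]pent-4-enoate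
Product: 14 (2R)-2-[(2S,6S)-1-acetyl-6-methylpiperidin-2-yl]-N-methoxy-N-methylpent-4-enamide
Conditions: MeNHOMe·HCl, Me2CHMgCl, THF, −20 to 0 °C
Reagents that add atoms: N,O-dimethylhydroxylamine hydrochloride CNOC.Cl
Why: Aminolysis of the methyl ester by the magnesium amide (Weinreb amide formation) is fast at low temperature and does not enolise the α-centre C11, while the tertiary acetamide is inert.

Step 8
Reactants: 14 (2R)-2-[(2S,6S)-1-acetyl-6-methylpiperidin-2-yl]-N-methoxy-N-methylpent-4-enamide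
Product: 15 (4R)-4-[(2S,6S)-1-acetyl-6-methylpiperidin-2-yl]hepta-1,6-dien-3-one
Conditions: CH2=CHMgBr, THF, 0 °C; inverse quench into cold 1 M HCl
Reagents that add atoms: vinylmagnesium bromide C=C[Mg]Br
Why: In this Weinreb ketone synthesis the chelated tetrahedral adduct prevents over-addition and collapses to the vinyl ketone only on acidic quench, which also traps the released amine before it can add to the enone.

Step 9
Reactants: 15 (4R)-4-[(2S,6S)-1-acetyl-6-methylpiperidin-2-yl]hepta-1,6-dien-3-one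
Product: 16 (5R)-5-[(2S,6S)-1-acetyl-6-methylpiperidin-2-yl]cyclopent-2-en-1-one
Conditions: second-generation Grubbs catalyst (5 mol %), CH2Cl2 (5 mM), 40 °C
Reagents that add atoms: none
Why: Ring-closing metathesis of the 1,6-diene closes ring C as a cyclopentenone with loss of ethylene under neutral conditions that do not epimerise C11.

Step 10
Reactants: 16 (5R)-5-[(2S,6S)-1-acetyl-6-methylpiperidin-2-yl]cyclopent-2-en-1-one
Product: 17 (1R,5R)-5-[(2S,6S)-1-acetyl-6-methylpiperidin-2-yl]-1-methylcyclopent-2-en-1-ol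
Conditions: MeLi, CeCl3 (anhydrous), THF, −78 °C; aq. NH4Cl
Reagents that add atoms: methyllithium [Li]C
Why: The non-basic organocerium reagent adds 1,2 to the enone carbonyl from the face anti to the bulky C11 substituent, which sets C3 (R) with the hydroxyl cis to the piperidine.

Step 11
Reactants: 18 cyclohex-1-ene-1-carbaldehyde; 19 malonic acid
Product: 20 (2E)-3-(cyclohex-1-en-1-yl)prop-2-enoic acid
Conditions: pyridine, piperidine (cat.), 95 °C; aq. HCl
Reagents that add atoms: none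
Why: Knoevenagel–Doebner condensation (aldol-type condensation followed by decarboxylation) gives the E-dienoic acid.

Step 12
Reactants: 20 (2E)-3-(cyclohex-1-en-1-yl)prop-2-enoic acid
Product: 21 (2E)-3-(cyclohex-1-en-1-yl)prop-2-enoyl chloride
Conditions: (COCl)2, DMF (cat.), CH2Cl2, 0 to 23 °C
Reagents that add atoms: oxalyl chloride O=C(Cl)C(Cl)=O
Why: Vilsmeier-type activation converts the acid into the acid chloride without touching the diene.

Step 13
Reactants: 17 (1R,5R)-5-[(2S,6S)-1-acetyl-6-methylpiperidin-2-yl]-1-methylcyclopent-2-en-1-ol; 21 (2E)-3-(cyclohex-1-en-1-yl)prop-2-enoyl chloride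
Product: 23 (1R,5R)-5-[(2S,6S)-1-acetyl-6-methylpiperidin-2-yl]-1-methylcyclopent-2-en-1-yl (2E)-3-(cyclohex-1-en-1-yl)prop-2-enoate, via lithium alkoxide 22 (not isolated)
Conditions: n-BuLi (1.0 equiv), THF, −78 °C; then 21, −78 to 0 °C
Reagents that add atoms: none
Why: O-acylation of the pre-formed lithium alkoxide is the standard way to esterify a hindered tertiary alcohol and avoids acid that would ionise the allylic C–O bond.

Step 14
Reactants: 23 (1R,5R)-5-[(2S,6S)-1-acetyl-6-methylpiperidin-2-yl]-1-methylcyclopent-2-en-1-yl (2E)-3-(cyclohex-1-en-1-yl)prop-2-enoate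
Product: 25 (3R,3aS,4S,4aS,9aR,11R)-11-[(2S,6S)-1-acetyl-6-methylpiperidin-2-yl]-3-methyl-3a,4,4a,5,6,7,8,9a-octahydro-3,4-ethanonaphtho[2,3-c]furan-1(3H)-one, via trans-lactone 24 (not isolated)
Conditions: toluene (0.01 M), BHT (0.1 equiv), sealed tube, 185 °C; then DBU (0.2 equiv), 23 °C
Reagents that add atoms: none
Why: In this ester-tethered intramolecular Diels–Alder reaction the three-atom tether forces the diene onto the cyclopentene face syn to the C3–O bond (C3a S, C4 S) through the exo transition state (H-4 and H-4a trans, C4a S), and DBU then epimerises C9a of the first-formed trans-lactone to the cis-fused lactone.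

Step 15
Reactants: 25 (3R,3aS,4S,4aS,9aR,11R)-11-[(2S,6S)-1-acetyl-6-methylpiperidin-2-yl]-3-methyl-3a,4,4a,5,6,7,8,9a-octahydro-3,4-ethanonaphtho[2,3-c]furan-1(3H)-one
Product: 26 (3R,3aS,4S,4aS,8aS,9R,9aS,11R)-11-[(2S,6S)-1-acetyl-6-methylpiperidin-2-yl]-8a,9-epoxy-3-methyldecahydro-3,4-ethanonaphtho[2,3-c]furan-1(3H)-one
Conditions: DMDO (dimethyldioxirane in acetone), CH2Cl2, 0 °C
Reagents that add atoms: dimethyldioxirane CC1(C)OO1
Why: Neutral epoxidation of the only electron-rich alkene occurs from the convex α face because the β face of ring B is capped by the cis-fused lactone and ring C, which sets C8a (S).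

Step 16
Reactants: 26 (3R,3aS,4S,4aS,8aS,9R,9aS,11R)-11-[(2S,6S)-1-acetyl-6-methylpiperidin-2-yl]-8a,9-epoxy-3-methyldecahydro-3,4-ethanonaphtho[2,3-c]furan-1(3H)-one
Product: 27 (3R,3aS,4S,4aS,8aS,11R)-11-[(2S,6S)-1-acetyl-6-methylpiperidin-2-yl]-8a-hydroxy-3-methyl-3a,4,4a,5,6,7,8,8a-octahydro-3,4-ethanonaphtho[2,3-c]furan-1(3H)-one
Conditions: DBU (0.5 equiv), CH2Cl2, 23 °C
Reagents that add atoms: none
Why: E1cB opening of the β,γ-epoxy lactone: the C9a enolate expels the C9–O bond to give the conjugated C9=C9a alkene and the tertiary alcohol with retention at C8a.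

## Compound list

1 | ethyl 5-oxohexanoate | CCOC(=O)CCCC(C)=O | starting material
2 | ethyl 4-(2-methyl-1,3-dioxolan-2-yl)butanoate | CCOC(=O)CCCC1(C)OCCO1 | intermediate
3 | 4-(2-methyl-1,3-dioxolan-2-yl)butanal | O=CCCCC1(C)OCCO1 | intermediate
4 | (S)-2-methylpropane-2-sulfinamide | CC(C)(C)[S@@](N)=O | starting material
5 | (S,E)-2-methyl-N-[4-(2-methyl-1,3-dioxolan-2-yl)butylidene]propane-2-sulfinamide | CC(C)(C)[S@](=O)/N=C/CCCC1(C)OCCO1 | intermediate
6 | methyl pent-4-enoate | COC(=O)CCC=C | starting material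
7 | lithium enolate of 6 (O–Li trans to the allyl-bearing chain) | CO/C(O[Li])=C\CC=C | intermediate (not isolated)
8 | triisopropoxytitanium (E)-enolate of 6 | CO/C(O[Ti](OC(C)C)(OC(C)C)OC(C)C)=C\CC=C | intermediate (not isolated)
9 | methyl (2R,3S)-3-{[(S)-tert-butylsulfinyl]amino}-6-(2-methyl-1,3-dioxolan-2-yl)-2-(prop-2-en-1-yl)hexanoate | COC(=O)[C@H](CC=C)[C@H](CCCC1(C)OCCO1)N[S@@](=O)C(C)(C)C | intermediate
10 | methyl (2R,3S)-3-amino-7-oxo-2-(prop-2-en-1-yl)octanoate | COC(=O)[C@H](CC=C)[C@@H](N)CCCC(C)=O | intermediate (not isolated)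
11 | methyl (2R)-2-[(2S)-6-methyl-2,3,4,5-tetrahydropyridin-2-yl]pent-4-enoate | COC(=O)[C@H](CC=C)[C@@H]1CCCC(C)=N1 | intermediate (not isolated)
12 | methyl (2R)-2-[(2S,6S)-6-methylpiperidin-2-yl]pent-4-enoate | COC(=O)[C@H](CC=C)[C@@H]1CCC[C@H](C)N1 | intermediate
13 | methyl (2R)-2-[(2S,6S)-1-acetyl-6-methylpiperidin-2-yl]pent-4-enoate | COC(=O)[C@H](CC=C)[C@@H]1CCC[C@H](C)N1C(C)=O | intermediate
14 | (2R)-2-[(2S,6S)-1-acetyl-6-methylpiperidin-2-yl]-N-methoxy-N-methylpent-4-enamide | CON(C)C(=O)[C@H](CC=C)[C@@H]1CCC[C@H](C)N1C(C)=O | intermediate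
15 | (4R)-4-[(2S,6S)-1-acetyl-6-methylpiperidin-2-yl]hepta-1,6-dien-3-one | C=CC(=O)[C@H](CC=C)[C@@H]1CCC[C@H](C)N1C(C)=O | intermediate
16 | (5R)-5-[(2S,6S)-1-acetyl-6-methylpiperidin-2-yl]cyclopent-2-en-1-one | O=C1C=CC[C@@H]1[C@@H]1CCC[C@H](C)N1C(C)=O | intermediate
17 | (1R,5R)-5-[(2S,6S)-1-acetyl-6-methylpiperidin-2-yl]-1-methylcyclopent-2-en-1-ol | CC(=O)N1[C@@H](C)CCC[C@H]1[C@H]1CC=C[C@@]1(C)O | intermediate
18 | cyclohex-1-ene-1-carbaldehyde | O=CC1=CCCCC1 | starting material
19 | malonic acid | OC(=O)CC(=O)O | starting material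
20 | (2E)-3-(cyclohex-1-en-1-yl)prop-2-enoic acid | OC(=O)/C=C/C1=CCCCC1 | intermediate
21 | (2E)-3-(cyclohex-1-en-1-yl)prop-2-enoyl chloride | ClC(=O)/C=C/C1=CCCCC1 | intermediate
22 | lithium alkoxide of 17 | CC(=O)N1[C@@H](C)CCC[C@H]1[C@H]1CC=C[C@@]1(C)O[Li] | intermediate (not isolated)
23 | (1R,5R)-5-[(2S,6S)-1-acetyl-6-methylpiperidin-2-yl]-1-methylcyclopent-2-en-1-yl (2E)-3-(cyclohex-1-en-1-yl)prop-2-enoate | CC(=O)N1[C@@H](C)CCC[C@H]1[C@H]1CC=C[C@@]1(C)OC(=O)/C=C/C1=CCCCC1 | intermediate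
24 | (3R,3aS,4S,4aS,9aS,11R)-11-[(2S,6S)-1-acetyl-6-methylpiperidin-2-yl]-3-methyl-3a,4,4a,5,6,7,8,9a-octahydro-3,4-ethanonaphtho[2,3-c]furan-1(3H)-one (trans-lactone, H-9a β) | CC(=O)N1[C@@H](C)CCC[C@H]1[C@H]1C[C@@H]2[C@H]3[C@H](C=C4CCCC[C@@H]24)C(=O)O[C@@]13C | intermediate (not isolated)
25 | (3R,3aS,4S,4aS,9aR,11R)-11-[(2S,6S)-1-acetyl-6-methylpiperidin-2-yl]-3-methyl-3a,4,4a,5,6,7,8,9a-octahydro-3,4-ethanonaphtho[2,3-c]furan-1(3H)-one (cis-lactone, C8a=C9) | CC(=O)N1[C@@H](C)CCC[C@H]1[C@H]1C[C@@H]2[C@H]3[C@@H](C=C4CCCC[C@@H]24)C(=O)O[C@@]13C | intermediate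
26 | (3R,3aS,4S,4aS,8aS,9R,9aS,11R)-11-[(2S,6S)-1-acetyl-6-methylpiperidin-2-yl]-8a,9-epoxy-3-methyldecahydro-3,4-ethanonaphtho[2,3-c]furan-1(3H)-one (α-epoxide) | CC(=O)N1[C@@H](C)CCC[C@H]1[C@H]1C[C@@H]2[C@H]3[C@@H]([C@H]4O[C@]45CCCC[C@@H]25)C(=O)O[C@@]13C | intermediate
27 | (3R,3aS,4S,4aS,8aS,11R)-11-[(2S,6S)-1-acetyl-6-methylpiperidin-2-yl]-8a-hydroxy-3-methyl-3a,4,4a,5,6,7,8,8a-octahydro-3,4-ethanonaphtho[2,3-c]furan-1(3H)-one (CNP0529632.1) | CC(=O)N1[C@@H](C)CCC[C@H]1[C@H]1C[C@@H]2[C@H]3C(=C[C@]4(O)CCCC[C@@H]24)C(=O)O[C@@]13C | target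

## Summary and risks

Total step count: 16. Longest linear sequence: 14 steps (steps 1–10 and 13–16, from 1); steps 11–12 make the diene arm.

The three steps most likely to fail:

Step 14 (intramolecular Diels–Alder reaction). The tertiary allylic ester 23 may ionise or eliminate the dienoic acid at 185 °C before it adds to the unactivated, neopentyl-flanked cyclopentene. The fallback sets out from 16 and comes back at 25. Luche reduction of 16 (NaBH4, CeCl3·7H2O, MeOH, −78 °C, hydride anti to the C11 substituent) gives (1R,5R)-5-[(2S,6S)-1-acetyl-6-methylpiperidin-2-yl]cyclopent-2-en-1-ol F1. Acylation by 21 (Et3N, DMAP, CH2Cl2) gives the secondary ester (1R,5R)-5-[(2S,6S)-1-acetyl-6-methylpiperidin-2-yl]cyclopent-2-en-1-yl (2E)-3-(cyclohex-1-en-1-yl)prop-2-enoate F2, which has no tertiary C–O bond. Heating as in step 14 gives the C3-unsubstituted trans-lactone cycloadduct F3, which DBU epimerises in the same flask to the C3-unsubstituted cis-lactone F4. Pyrrolidine and AlMe3 open the lactone to the hydroxy pyrrolidine amide F5, and Dess–Martin periodinane oxidises it to the C3 keto amide F6. MeLi/CeCl3 adds from the convex α face to give the tertiary carbinol amide F7, and TsOH in warm toluene closes the lactone with loss of pyrrolidine to give 25.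

Step 13 (acylation of the congested tertiary allylic alkoxide). The alkoxide sits cis to the piperidine and may acylate slowly or attack the acetamide instead. The fallback sets out from 17 and comes back at 23. DCC coupling of 17 with diethylphosphonoacetic acid, which acylates through the unhindered phosphonoketene, gives (1R,5R)-5-[(2S,6S)-1-acetyl-6-methylpiperidin-2-yl]-1-methylcyclopent-2-en-1-yl 2-(diethoxyphosphoryl)acetate F8. A Horner–Wadsworth–Emmons olefination with aldehyde 18 (LiCl, DBU, MeCN) then builds the E-dienoate in place and gives 23.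

Step 15 (epoxidation). Face selectivity may be incomplete, or the acid- and base-sensitive epoxide may not survive isolation. The fallback sets out from 25 and comes back at 27, bypassing 26. LiN(SiMe3)2 (THF, −78 °C) then PhSeCl selenenylates the lactone dienolate at C9a from the convex α face to give the 9a-(phenylselanyl) lactone F9. H2O2 (pyridine, CH2Cl2, 0 °C) oxidises it to the selenoxide F10, whose [2,3]-sigmatropic shift carries oxygen suprafacially to the α face of C8a to give the C8a selenenate F11, hydrolysed in the same flask to 27.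

Further compounds

F1 | step 14 | (1R,5R)-5-[(2S,6S)-1-acetyl-6-methylpiperidin-2-yl]cyclopent-2-en-1-ol | CC(=O)N1[C@@H](C)CCC[C@H]1[C@H]1CC=C[C@H]1O
F2 | step 14 | (1R,5R)-5-[(2S,6S)-1-acetyl-6-methylpiperidin-2-yl]cyclopent-2-en-1-yl (2E)-3-(cyclohex-1-en-1-yl)prop-2-enoate | CC(=O)N1[C@@H](C)CCC[C@H]1[C@H]1CC=C[C@H]1OC(=O)/C=C/C1=CCCCC1
F3 | step 14 | C3-unsubstituted trans-lactone cycloadduct, (3R,3aS,4S,4aS,9aS,11R)-11-[(2S,6S)-1-acetyl-6-methylpiperidin-2-yl]-3a,4,4a,5,6,7,8,9a-octahydro-3,4-ethanonaphtho[2,3-c]furan-1(3H)-one | CC(=O)N1[C@@H](C)CCC[C@H]1[C@H]1C[C@@H]2[C@H]3[C@H](C=C4CCCC[C@@H]24)C(=O)O[C@@H]13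
F4 | step 14 | C3-unsubstituted cis-lactone, (3R,3aS,4S,4aS,9aR,11R)-11-[(2S,6S)-1-acetyl-6-methylpiperidin-2-yl]-3a,4,4a,5,6,7,8,9a-octahydro-3,4-ethanonaphtho[2,3-c]furan-1(3H)-one | CC(=O)N1[C@@H](C)CCC[C@H]1[C@H]1C[C@@H]2[C@H]3[C@@H](C=C4CCCC[C@@H]24)C(=O)O[C@@H]13
F5 | step 14 | hydroxy pyrrolidine amide (ring-opened F4: C3 secondary alcohol, C9a–C(=O)-pyrrolidin-1-yl) | CC(=O)N1[C@@H](C)CCC[C@H]1[C@H]1C[C@@H]2[C@@H]([C@@H](C=C4CCCC[C@@H]24)C(=O)N5CCCC5)[C@H]1O
F6 | step 14 | C3 keto amide (C3 ketone of F5) | CC(=O)N1[C@@H](C)CCC[C@H]1[C@H]1C[C@@H]2[C@@H]([C@@H](C=C4CCCC[C@@H]24)C(=O)N5CCCC5)C1=O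
F7 | step 14 | tertiary carbinol amide ((3R)-3-hydroxy-3-methyl analogue of F5) | CC(=O)N1[C@@H](C)CCC[C@H]1[C@H]1C[C@@H]2[C@@H]([C@@H](C=C4CCCC[C@@H]24)C(=O)N5CCCC5)[C@@]1(C)O
F8 | step 13 | (1R,5R)-5-[(2S,6S)-1-acetyl-6-methylpiperidin-2-yl]-1-methylcyclopent-2-en-1-yl 2-(diethoxyphosphoryl)acetate | CC(=O)N1[C@@H](C)CCC[C@H]1[C@H]1CC=C[C@@]1(C)OC(=O)CP(=O)(OCC)OCC
F9 | step 15 | 9a-(phenylselanyl) lactone (25 with α-SePh at C9a) | CC(=O)N1[C@@H](C)CCC[C@H]1[C@H]1C[C@@H]2[C@H]3[C@](C=C4CCCC[C@@H]24)([Se]c5ccccc5)C(=O)O[C@@]13C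
F10 | step 15 | selenoxide of F9 | CC(=O)N1[C@@H](C)CCC[C@H]1[C@H]1C[C@@H]2[C@H]3[C@](C=C4CCCC[C@@H]24)([Se](=O)c5ccccc5)C(=O)O[C@@]13C
F11 | step 15 | C8a selenenate (27 with O–SePh at C8a) | CC(=O)N1[C@@H](C)CCC[C@H]1[C@H]1C[C@@H]2[C@H]3C(=C[C@]4(O[Se]c5ccccc5)CCCC[C@@H]24)C(=O)O[C@@]13C
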